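Ring B plus the C4 gem-dimethyl carbon are the ten carbons of (R)-carvone: its ketone is C9, its ring methyl C17, its stereocentre C5 and its isopropenyl carbon C4. Everything rests on bridging C10 and C4, which sit 1,3 on carvone, with acrolein as C1–C2–C3. After α′-methylation (C20), one flask closes ring A: the enolate is alkylated at C10 by the acrolein–Me3SiI adduct (C1–C10), then iron-hydride hydrogen-atom transfer to the isopropenyl group sends the tertiary C4 radical onto the unmasked aldehyde (C3–C4, 3β-OH). The precursor is 6-methylcarvone, a monocyclic dienone. Enone saturation, a C9 spiro-epoxide opened by a furylmethyl Grignard, acetylation and furan oxidation finish.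

Key step: step 2

Remark: the decalins are numbered as in labdanes (C17 on C8, C18 and C19 on C4, C20 on C10, side chain C11 to C16; α is the face of H5, β the face of C20).
Remark: 2 forms together with some of its C6 epimer; both give the same enolate in step 2, so the mixture is used and the trans isomer is drawn.

Step 1
Reactants: 1 (R)-(−)-carvone
Product: 2 trans-6-methylcarvone
Conditions: LiN(i-Pr)2, THF, −78 °C; then MeI, −78 to 0 °C
Reagents that add atoms: iodomethane CI
Why: Kinetic α′-deprotonation gives the cross-conjugated lithium dienolate, and its SN2 methylation (enolate alkylation) installs C20 mainly anti to the isopropenyl group, a centre that is re-enolised in step 2 so its configuration is immaterial.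

Step 2
Reactants: 2 trans-6-methylcarvone; 3 acrolein
Product: 6 bicyclic hydroxy enone (3β-hydroxy-4,4,8,10-tetramethyl-5α-decal-7-en-9-one), via silyl enol ether 4 (not isolated), via keto aldehyde 5 (not isolated)
Conditions: LiN(i-Pr)2, THF, −78 °C; then ICH2CH=CHOSiMe3 (from 3 and Me3SiI, CH2Cl2, −78 °C), −78 to −20 °C; then AcOH (cat.), EtOH, 20 °C; then Fe(acac)3 (30 mol %), PhSiH3, 60 °C
Reagents that add atoms: none
Why: The kinetic cross-conjugated lithium dienolate of 2 is C-alkylated by SN2 displacement at the allylic iodide ICH2CH=CHOSiMe3 (enolate alkylation with an allylic halide, here a conjugate-addition equivalent of acrolein whose neutral silyl enol ether product cannot undergo the second intramolecular Michael addition that acrylate-type acceptors suffer with carvone enolates), which forms C1–C10. Acid-catalysed ethanolysis unmasks aldehyde 5, and the iron hydride formed from Fe(acac)3 and PhSiH3 transfers a hydrogen atom to the CH2 terminus of the isopropenyl group (Markovnikov HAT), giving the tertiary C4 radical that adds to the formyl carbon and forms C3–C4, after which the alkoxy radical is reduced to the alcohol. The closest known reaction type is the iron-hydride HAT-initiated reductive radical cyclisation of alkene-tethered ketones. Ring A closes in the 6-exo-trig mode on the C=O bond through a chair transition state, and the fusion must be trans because the two arms are trans-diequatorial on ring B. C10 is set by the C5 stereocentre of carvone (the electrophile enters anti to the isopropenyl group, leaving the methyl cis to it), C5 is untouched, and C3 should form as the 3β (equatorial) alcohol with the formyl oxygen pseudo-equatorial in the chair. The step needs HAT to the electron-rich 1,1-disubstituted alkene rather than to the electron-poor trisubstituted enone and cyclisation faster than quenching of the radical, which the alkene polarity and the six-membered exo closure onto an aldehyde should secure.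

Step 3
Reactants: 6 bicyclic hydroxy enone
Product: 8 saturated hydroxy ketone (8α-methyl), via 8-epi ketone 7 (not isolated)
Conditions: H2 (1 atm), Pd/C, EtOAc, 20 °C; then NaOMe (cat.), MeOH, 20 °C
Reagents that add atoms: none
Why: Heterogeneous hydrogenation saturates the enone C7=C8 bond from the α face, away from the axial C10 methyl group, and methoxide then epimerises C8 through the enolate to the equatorial 8α-methyl ketone under thermodynamic control.

Step 4
Reactants: 8 saturated hydroxy ketone
Product: 9 exocyclic alkene (C9=C11H2)
Conditions: Ph3PCH3Br, KOt-Bu, toluene, 90 °C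
Reagents that add atoms: methyltriphenylphosphonium bromide C[P+](c1ccccc1)(c1ccccc1)c1ccccc1.[Br-]
Why: Wittig methylenation with excess salt-free ylide at elevated temperature converts hindered ketones, the 3-hydroxyl being carried as its alkoxide and C8 remaining equatorial under the equilibrating base.

Step 5
Reactants: 9 exocyclic alkene
Product: 10 9α,11-spiro-epoxide
Conditions: mCPBA, NaHCO3, CH2Cl2, 0 °C
Reagents that add atoms: 3-chloroperoxybenzoic acid OOC(=O)c1cccc(Cl)c1
Why: Prilezhaev epoxidation delivers oxygen to the exocyclic alkene from the α face because the axial C10 methyl group shields the β face, which sets C9 with oxygen α and C11 β.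

Step 6
Reactants: 11 furan-3-ylmethanol
Product: 12 3-(chloromethyl)furan
Conditions: SOCl2, pyridine, Et2O, 0 °C
Reagents that add atoms: thionyl chloride ClS(Cl)=O
Why: Chlorodehydroxylation of the primary alcohol through its chlorosulfite (SN2 by chloride, pyridine as acid scavenger) provides the halide needed for the Grignard reagent.

Step 7
Reactants: 10 9α,11-spiro-epoxide; 12 3-(chloromethyl)furan
Product: 13 furan diol (15,16-epoxy-8βH-labda-13(16),14-diene-3β,9α-diol)
Conditions: 12, Mg, THF, 0 °C; then Li2CuCl4 (5 mol %), 10, THF, −30 to 0 °C; aq. NH4Cl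
Reagents that add atoms: none
Why: Copper-catalysed SN2 opening of the 1,1-disubstituted epoxide by the furylmethyl Grignard reagent occurs at the unsubstituted C11, so C11–C12 forms while the C9–O bond and hence the 9α-hydroxyl are retained, with excess reagent covering the free 3-hydroxyl.

Step 8
Reactants: 13 furan diol
Product: 14 furan acetate (3-O-acetyl derivative of 13)
Conditions: Ac2O, pyridine, 20 °C
Reagents that add atoms: acetic anhydride CC(=O)OC(C)=O
Why: Acetylation in pyridine without an acyl-transfer catalyst esterifies the secondary equatorial 3β-hydroxyl only, the tertiary 9α-hydroxyl next to the quaternary C10 being too hindered.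

Step 9
Reactants: 14 furan acetate
Product: 17 target butenolide, via endoperoxide 15 (not isolated), via hydroxybutenolide 16 (not isolated)
Conditions: O2, hν, tetraphenylporphyrin (cat.), i-Pr2NEt, CH2Cl2, −78 °C; then NaBH4, EtOH, 0 °C; then aq. HCl to pH 3
Reagents that add atoms: dioxygen O=O
Why: Singlet oxygen adds [4+2] across the furan, the hindered amine removes the less hindered bridgehead proton at C15 (Kornblum–DeLaMare fragmentation) to give the hydroxybutenolide with C15 as carbonyl and C16 as lactol, and borohydride reduction of its open aldehyde form followed by relactonisation leaves C16 as OCH2.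

Compound list
1 | (R)-(−)-carvone, (5R)-2-methyl-5-(prop-1-en-2-yl)cyclohex-2-en-1-one | CC1=CC[C@H](CC1=O)C(C)=C | starting material
2 | trans-6-methylcarvone, (5R,6S)-2,6-dimethyl-5-(prop-1-en-2-yl)cyclohex-2-en-1-one | C[C@H]1[C@@H](CC=C(C)C1=O)C(C)=C | intermediate
3 | acrolein (prop-2-enal) | C=CC=O | starting material
4 | silyl enol ether, (5S,6S)-2,6-dimethyl-5-(prop-1-en-2-yl)-6-[(2Z)-3-(trimethylsilyloxy)prop-2-en-1-yl]cyclohex-2-en-1-one | C[Si](C)(C)O/C=C\C[C@@]1(C)[C@@H](CC=C(C)C1=O)C(C)=C | intermediate
5 | keto aldehyde, 3-[(1S,6S)-1,3-dimethyl-2-oxo-6-(prop-1-en-2-yl)cyclohex-3-en-1-yl]propanal | O=CCC[C@@]1(C)[C@@H](CC=C(C)C1=O)C(C)=C | intermediate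
6 | bicyclic hydroxy enone, (4aS,6S,8aS)-6-hydroxy-2,5,5,8a-tetramethyl-4a,5,6,7,8,8a-hexahydronaphthalen-1(4H)-one (3β-OH, 5α-H, 10β-CH3, C7=C8, C9=O) | O[C@H]1CC[C@@]2(C)[C@@H](CC=C(C)C2=O)C1(C)C | intermediate
7 | 8-epi ketone, (2S,4aS,6S,8aS)-6-hydroxy-2,5,5,8a-tetramethyloctahydronaphthalen-1(2H)-one (8β-methyl, axial) | O[C@H]1CC[C@@]2(C)[C@@H](CC[C@H](C)C2=O)C1(C)C | intermediate
8 | saturated hydroxy ketone, (2R,4aS,6S,8aS)-6-hydroxy-2,5,5,8a-tetramethyloctahydronaphthalen-1(2H)-one (8α-methyl, equatorial) | O[C@H]1CC[C@@]2(C)[C@@H](CC[C@@H](C)C2=O)C1(C)C | intermediate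
9 | exocyclic alkene, trans-decalin with 3β-OH, 4,4-dimethyl, 5α-H, 8α-methyl, 10β-methyl and C9=C11H2 | O[C@H]1CC[C@@]2(C)[C@@H](CC[C@@H](C)C2=C)C1(C)C | intermediate
10 | 9α,11-spiro-epoxide of 9 (oxirane oxygen α, C11 β) | O[C@H]1CC[C@@]2(C)[C@@H](CC[C@@H](C)[C@]23CO3)C1(C)C | intermediate
11 | furan-3-ylmethanol | OCc1ccoc1 | starting material
12 | 3-(chloromethyl)furan | ClCc1ccoc1 | intermediate
13 | furan diol, 15,16-epoxy-8βH-labda-13(16),14-diene-3β,9α-diol | O[C@H]1CC[C@@]2(C)[C@@H](CC[C@@H](C)[C@]2(O)CCc2ccoc2)C1(C)C | intermediate
14 | furan acetate, 3β-acetoxy-15,16-epoxy-8βH-labda-13(16),14-dien-9α-ol | CC(=O)O[C@H]1CC[C@@]2(C)[C@@H](CC[C@@H](C)[C@]2(O)CCc2ccoc2)C1(C)C | intermediate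
15 | endoperoxide, C15/C16 adduct of singlet oxygen to the furan of 14 (bridgehead epimers) | CC(=O)O[C@H]1CC[C@@]2(C)[C@@H](CC[C@@H](C)[C@]2(O)CCC2=CC3OOC2O3)C1(C)C | intermediate
16 | hydroxybutenolide, 3β-acetoxy-9α-hydroxy labd-13-ene with C15 lactone carbonyl and C16 lactol (C16 epimers) | CC(=O)O[C@H]1CC[C@@]2(C)[C@@H](CC[C@@H](C)[C@]2(O)CCC2=CC(=O)OC2O)C1(C)C | intermediate
17 | target, 3β-acetoxy-9α-hydroxy-8βH-labd-13-ene butenolide (C15 carbonyl, C16 OCH2) | CC(=O)O[C@H]1CC[C@@]2(C)[C@@H](CC[C@@H](C)[C@]2(O)CCC2=CC(=O)OC2)C1(C)C | target

Total steps: 9. Longest linear sequence: 8 steps (steps 1 to 5 and 7 to 9; step 6 is a side branch).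

Steps most likely to fail

Step 2. Silyl transfer from the iodide to the lithium enolate would liberate acrolein and divert the enolate into a double Michael addition across the enone. In the radical stage, addition to the formyl group is reversible, so hydrogen-atom quenching of the C4 radical or poor face selectivity at C3 can erode the annulation. The fallback is stepwise, with an irreversible radical acceptor and C3 set by hydride. From 2, alkylation with 2-(2-bromoethyl)-1,3-dioxolane (LiN(i-Pr)2, DMPU, NaI) gives dioxolane F1. Aqueous HCl releases keto aldehyde 5, now isolated, and NH2OH·HCl in pyridine followed by Ac2O converts it into nitrile F2. Fe(acac)3 and PhSiH3 in EtOH cyclise the tertiary radical onto the nitrile, and acidic work-up hydrolyses the imine to enedione F3. NaBH4 in MeOH/CH2Cl2 at −78 °C should reduce only the saturated C3 ketone from the α face, which returns to 6.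

Step 7. Magnesium salts can rearrange the spiro-epoxide to the C9 aldehyde, substitution at the neopentyl-like C11 may be slow, and the furylmethyl Grignard reagent can couple through furan C2.

Step 4. The basic ylide may enolise the hindered ketone towards C8 faster than it adds, so conversion stalls. The fallback is nucleophilic addition followed by Peterson elimination. From 8, Me3SiCH2MgCl with CeCl3 adds to C9 from the α face to give hydroxysilane F4, and KH in THF eliminates trimethylsilanolate, which returns to 9.

Further compounds
F1 | step 2 | dioxolane, 6-methylcarvone with a 2-(1,3-dioxolan-2-yl)ethyl group at C6 trans to the isopropenyl group | C1(OCCO1)CC[C@@]2(C)[C@@H](CC=C(C)C2=O)C(C)=C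
F2 | step 2 | nitrile, 3-[(1S,6S)-1,3-dimethyl-2-oxo-6-(prop-1-en-2-yl)cyclohex-3-en-1-yl]propanenitrile | N#CCC[C@@]1(C)[C@@H](CC=C(C)C1=O)C(C)=C
F3 | step 2 | enedione, 3-oxo analogue of 6 (C3=O, C9=O, C7=C8) | O=C1CC[C@@]2(C)[C@@H](CC=C(C)C2=O)C1(C)C
F4 | step 4 | hydroxysilane, 9β-hydroxy-9α-[(trimethylsilyl)methyl] adduct of 8 | O[C@H]1CC[C@@]2(C)[C@@H](CC[C@@H](C)[C@@]2(O)C[Si](C)(C)C)C1(C)C
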